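**Plan**

- Numbering: C1 lactone carbonyl, C2, C3 (peroxy CH), C4 (methylated ring-fusion carbon), C5, C6 (peroxy carbon with methyl and the arylnonyl chain). The 1,2-dioxane is O–O–C3–C4–C5–C6 and the γ-lactone is C1–C2–C3–C4–O.
- Retrosynthetic cuts, in order: the lactone (C1 oxidation level and C2–C3, traced back to a C3 allyl group), the C6–O peroxide bond, C6–C7 (alkene–alkyne), C4–C5, and the aryl–alkyl bond of the chain.
- Enabling feature: C6 is a fully substituted peroxy carbon bearing a methyl group, so it can be the internal carbon of a C6=CH2 alkene that an iodonium ion activates for Markovnikov attack by a hydroperoxide oxygen anchored at C3. The first two chain carbons stay as an alkyne until the ring is closed.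
- Forward: the arylnonyne and the (S)-bromoallyl carbinol (C3–C6) are made separately and joined by Sonogashira coupling. The acetal becomes the methoxy hydroperoxide, the 1,2-dioxane closes first (iodonium, 6-exo), and the lactone closes last.
- Stereochemistry: C4 from (R)-lactic acid by self-regeneration of stereocentres; C6 from C4 through the chair transition state of the iodonium closure; C3 from C4 by allyl delivery through a silicon tether on the C4 oxygen.

Key step: step 11

Remark: the phenol is carried as a triisopropylsilyl ether, chosen because it should withstand carbonate in methanol; C3 is carried as an epimer mixture from step 10 to step 14 because it is ionised in step 15.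

**Route**

Step 1
Reactants: 1 4-bromophenol
Product: 2 (4-bromophenoxy)triisopropylsilane
Conditions: TIPSCl, imidazole, DMF, rt
Reagents that add atoms: triisopropylsilyl chloride, CC(C)[Si](Cl)(C(C)C)C(C)C
Why: Standard silylation of a phenol; the hindered aryl silyl ether should survive the Grignard, acetylide, carbonate, Lewis acid and oxidation steps and is removable with fluoride.

Step 2
Reactants: 2 (4-bromophenoxy)triisopropylsilane; 3 1,7-dibromoheptane
Product: 5 [4-(7-bromoheptyl)phenoxy]triisopropylsilane, via aryl Grignard reagent 4 (not isolated)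
Conditions: Mg, THF, reflux; then added to 3 (3 equiv), Li2CuCl4 (3 mol%), THF, −10 °C → rt
Reagents that add atoms: none
Why: Copper-catalysed Kumada-type sp2–sp3 cross-coupling of an aryl Grignard reagent with a primary alkyl bromide; the excess of dibromide should suppress double arylation.

Step 3
Reactants: 5 [4-(7-bromoheptyl)phenoxy]triisopropylsilane; 6 lithium (trimethylsilyl)acetylide
Product: 7 trimethyl(9-{4-[(triisopropylsilyl)oxy]phenyl}non-1-yn-1-yl)silane
Conditions: 6 (0.5 M in THF, 1.5 equiv), DMPU, THF, −78 °C → rt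
Reagents that add atoms: none
Why: SN2 alkylation of a lithium acetylide by a primary bromide in a dipolar cosolvent; the C-silyl cap prevents a second alkylation and the aryl silyl ether is inert to the acetylide.

Step 4
Reactants: 7 trimethyl(9-{4-[(triisopropylsilyl)oxy]phenyl}non-1-yn-1-yl)silane
Product: 8 triisopropyl[4-(non-8-yn-1-yl)phenoxy]silane
Conditions: K2CO3 (0.3 equiv), MeOH–THF, rt
Reagents that add atoms: none
Why: Methanolysis of the alkynyl C–Si bond is fast under catalytic carbonate, whereas the hindered aryl TIPS ether should remain intact over the short reaction time.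

Step 5
Reactants: 9 (R)-lactic acid; 10 pivalaldehyde
Product: 11 (2R,5R)-2-tert-butyl-5-methyl-1,3-dioxolan-4-one (cis)
Conditions: TsOH·H2O (cat.), H2SO4 (cat.), pentane, reflux with azeotropic removal of water; recrystallisation (Et2O–pentane, −78 °C)
Reagents that add atoms: none
Why: Acid-catalysed acetalisation under thermodynamic control should favour the cis-dioxolanone, whose acetal centre (2R) is fixed by the lactate stereocentre and which is enriched by crystallisation.

Step 6
Reactants: 11 (2R,5R)-2-tert-butyl-5-methyl-1,3-dioxolan-4-one; 12 2,3-dibromopropene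
Product: 14 (2R,5S)-5-(2-bromoprop-2-en-1-yl)-2-tert-butyl-5-methyl-1,3-dioxolan-4-one, via lithium enolate 13 (not isolated)
Conditions: LDA (1.05 equiv), THF, −78 °C; then 12 (1.5 equiv), −78 → −20 °C
Reagents that add atoms: none
Why: Enolate alkylation with self-regeneration of the stereocentre: the allylic bromide should attack the planar enolate anti to the tert-butyl group, which sets the quaternary carbinol carbon (the future C4) as S.

Step 7
Reactants: 14 (2R,5S)-5-(2-bromoprop-2-en-1-yl)-2-tert-butyl-5-methyl-1,3-dioxolan-4-one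
Product: 15 (2R,5S)-5-(2-bromoprop-2-en-1-yl)-2-tert-butyl-5-methyl-1,3-dioxolan-4-ol (both epimers at the lactol carbon)
Conditions: DIBAL-H (1.2 equiv), CH2Cl2, −78 °C; aq. potassium sodium tartrate
Reagents that add atoms: none
Why: Partial reduction of the dioxolanone carbonyl; the tetrahedral aluminium hemiacetal is stable at −78 °C, so reduction should stop at the lactol, and the vinyl bromide is inert.

Step 8
Reactants: 15 (2R,5S)-5-(2-bromoprop-2-en-1-yl)-2-tert-butyl-5-methyl-1,3-dioxolan-4-ol
Product: 16 (2S)-4-bromo-1,1-dimethoxy-2-methylpent-4-en-2-ol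
Conditions: HC(OMe)3, MeOH, CSA (cat.), 50 °C; Et3N quench
Reagents that add atoms: methanol, CO; trimethyl orthoformate, COC(OC)OC
Why: Acid-catalysed transacetalisation in excess methanol should exchange the lactol and the pivalaldehyde acetal for the open dimethyl acetal while the orthoformate removes the water formed; the carbinol stereocentre is not touched.

Step 9
Reactants: 16 (2S)-4-bromo-1,1-dimethoxy-2-methylpent-4-en-2-ol; 8 triisopropyl[4-(non-8-yn-1-yl)phenoxy]silane
Product: 17 (2S)-1,1-dimethoxy-2-methyl-4-methylidene-13-{4-[(triisopropylsilyl)oxy]phenyl}tridec-5-yn-2-ol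
Conditions: Pd(PPh3)2Cl2 (3 mol%), CuI (6 mol%), Et3N, THF, 45 °C, degassed
Reagents that add atoms: none
Why: Sonogashira coupling of a 2-bromo-1-alkene with a terminal alkyne; the free tertiary alcohol and the acetal are tolerated, and exclusion of oxygen limits alkyne homocoupling.

Step 10
Reactants: 17 (2S)-1,1-dimethoxy-2-methyl-4-methylidene-13-{4-[(triisopropylsilyl)oxy]phenyl}tridec-5-yn-2-ol
Product: 18 (2S)-1-hydroperoxy-1-methoxy-2-methyl-4-methylidene-13-{4-[(triisopropylsilyl)oxy]phenyl}tridec-5-yn-2-ol (both epimers at the peroxy carbon, C3 of the target numbering)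
Conditions: anhydrous H2O2 in Et2O (5 equiv), BF3·OEt2 (10 mol%), 0 °C; NaHCO3 quench
Reagents that add atoms: hydrogen peroxide, OO
Why: Acid-catalysed perhydrolysis of a dimethyl acetal, in which one methoxy group is exchanged for the more nucleophilic hydrogen peroxide, should give the α-methoxy hydroperoxide when stopped at mono-exchange; both epimers are usable.

Step 11
Reactants: 18 the C3 methoxy hydroperoxide; 19 N-iodosuccinimide
Product: 20 (4S,6S)-6-(iodomethyl)-3-methoxy-4-methyl-6-(9-{4-[(triisopropylsilyl)oxy]phenyl}non-1-yn-1-yl)-1,2-dioxan-4-ol (both C3 anomers)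
Conditions: 19 (1.3 equiv), NaHCO3 (solid), CH2Cl2, 0 °C, dark
Reagents that add atoms: none
Why: NIS transfers I+ to the terminal CH2 of the 1,1-disubstituted enyne alkene, positive charge develops at C6 (tertiary and propargylic), and the terminal oxygen of the C3 hydroperoxide adds there in Markovnikov fashion while succinimide takes up the proton. The closest known reaction type is the iodonium-induced cyclisation of unsaturated α-alkoxy hydroperoxides to 3-alkoxy-1,2-dioxanes, the peroxide counterpart of iodoetherification. The 1,2-dioxane (O–O–C3–C4–C5–C6) closes in the 6-exo-trig mode; 4-exo attack by the C4 hydroxyl and 7-endo attack at the CH2 terminus are disfavoured by strain and by charge distribution. The new stereocentre C6 is controlled by the C4 stereocentre through a chair transition state with the C4 methyl equatorial and the C4 hydroxyl axial, in which the rod-shaped alkynyl group takes the axial site syn to that hydroxyl and the bulkier CH2–I terminus stays equatorial, so the chain ends up cis to the C4 oxygen (6S here, 6R once the chain is saturated). The step needs chemoselectivity for the alkene over the alkyne and the arene and facial selectivity at C6: the alkene is the most electron-rich π bond and is trapped intramolecularly as soon as it is activated, the silyl-capped arene should not react with NIS without acid, and the small steric demand of the alkyne against CH2I secures the facial bias. The C3 anomers need no separation because C3 is ionised in step 15.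

Step 12
Reactants: 20 the 6-(iodomethyl)-6-alkynyl-3-methoxy-1,2-dioxan-4-ol
Product: 22 (4S,6R)-6-(iodomethyl)-3-methoxy-4-methyl-6-(9-{4-[(triisopropylsilyl)oxy]phenyl}nonyl)-1,2-dioxan-4-ol, via Z-alkene 21 (not isolated)
Conditions: KO2CN=NCO2K (20 equiv, portions), AcOH (40 equiv, slow addition), MeOH–CH2Cl2, 0 °C → rt, repeated until 21 is consumed
Reagents that add atoms: none
Why: Diimide reduction transfers hydrogen to the C≡C and then the C=C bond by a concerted syn pathway that should leave the O–O bond, the C–I bond and the aryl silyl ether untouched; saturating the alkyne here removes the ionisable propargylic peroxide and a radical acceptor before steps 13 and 15.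

Step 13
Reactants: 22 the 6-(iodomethyl)-6-nonyl-3-methoxy-1,2-dioxan-4-ol
Product: 23 (4S,6R)-3-methoxy-4,6-dimethyl-6-(9-{4-[(triisopropylsilyl)oxy]phenyl}nonyl)-1,2-dioxan-4-ol
Conditions: Bu3SnH (5 equiv, 1 M), Et3B (0.2 equiv), air, PhMe, 0 °C
Reagents that add atoms: none
Why: Radical chain deiodination with tin hydride; the high stannane concentration and low temperature should let hydrogen abstraction outrun intramolecular attack of the β-peroxy radical on the O–O bond (epoxide formation).

Step 14
Reactants: 23 the 3-methoxy-4,6-dimethyl-1,2-dioxan-4-ol; 24 allyl(chloro)dimethylsilane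
Product: 25 {[(4S,6R)-3-methoxy-4,6-dimethyl-6-(9-{4-[(triisopropylsilyl)oxy]phenyl}nonyl)-1,2-dioxan-4-yl]oxy}dimethyl(prop-2-en-1-yl)silane
Conditions: 24 (2 equiv), imidazole (3 equiv), DMAP (cat.), CH2Cl2, rt; filtration through Et3N-deactivated silica
Reagents that add atoms: none
Why: Silylation of the tertiary C4 alcohol with a small chlorosilane under mildly basic conditions that should not trigger base-induced peroxide fragmentation; it places the allylsilane on the C4 oxygen.

Step 15
Reactants: 25 the C4 O-allyldimethylsilyl ether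
Product: 27 (3S,4S,6R)-4,6-dimethyl-3-(prop-2-en-1-yl)-6-(9-{4-[(triisopropylsilyl)oxy]phenyl}nonyl)-1,2-dioxan-4-ol, via silyl triflate 26 (not isolated)
Conditions: TMSOTf (1.2 equiv), CH2Cl2 (0.01 M), −78 → −40 °C; sat. NaHCO3; then citric acid, MeOH–H2O, rt
Reagents that add atoms: none
Why: Proposed new method: TMSOTf should ionise the C3 methoxy group to a cyclic peroxycarbenium ion, which the allylsilane tethered to the C4 oxygen can reach only on the face cis to that oxygen (SE2′ through a seven-membered transition state), so the allyl group is delivered to C3 as the 3S epimer and hydrolysis of the resulting silyl triflate frees the C4 alcohol; the closest known reaction types are the intermolecular Hosomi–Sakurai allylation of peroxycarbenium ions from 3-alkoxy-1,2-dioxanes and 3-alkoxy-1,2-dioxolanes and the temporary-silicon-tethered allylation of glycosyl oxocarbenium ions from a neighbouring oxygen, which gives 1,2-cis C-allyl glycosides.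

Step 16
Reactants: 27 the 3-allyl-1,2-dioxan-4-ol
Product: 30 O-triisopropylsilyl plakortolide F lactol (C1 hemiacetal of the cis-fused bicycle; both C1 epimers), via vicinal diol 28 (not isolated), via hydroxy aldehyde 29 (not isolated)
Conditions: OsO4 (2 mol%), NaIO4 (4 equiv), 2,6-lutidine (2 equiv), dioxane–H2O (3:1), rt
Reagents that add atoms: osmium tetroxide, O=[Os](=O)(=O)=O; sodium periodate, [Na+].[O-]I(=O)(=O)=O; water, O
Why: Lemieux–Johnson cleavage of the terminal alkene; the aldehyde should be trapped at once by the cis C4 hydroxyl as the five-membered lactol, and neither periodate nor catalytic osmium attacks a dialkyl peroxide.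

Step 17
Reactants: 30 the lactol
Product: 31 O-triisopropylsilyl plakortolide F, (3S,4S,6R)
Conditions: PhI(OAc)2 (1.5 equiv), TEMPO (0.2 equiv), CH2Cl2, rt
Reagents that add atoms: none
Why: Oxoammonium (TEMPO) oxidation of a lactol to the γ-lactone under neutral to weakly acidic conditions, which avoids base-induced E1cB opening of the β-peroxy lactone.

Step 18
Reactants: 31 O-triisopropylsilyl plakortolide F
Product: 32 plakortolide F
Conditions: TBAF (1.2 equiv), AcOH (1.5 equiv), THF, 0 °C
Reagents that add atoms: none
Why: Fluoride-mediated desilylation cleaves the aryl Si–O bond rapidly, and the acetic acid buffer should protonate the phenoxide at once and keep the β-peroxy lactone from base-induced β-elimination.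

**Compound list**

1 | 4-bromophenol | Oc1ccc(Br)cc1 | starting material
2 | (4-bromophenoxy)triisopropylsilane | CC(C)[Si](Oc1ccc(Br)cc1)(C(C)C)C(C)C | intermediate
3 | 1,7-dibromoheptane | BrCCCCCCCBr | starting material
4 | {4-[(triisopropylsilyl)oxy]phenyl}magnesium bromide | CC(C)[Si](Oc1ccc([Mg]Br)cc1)(C(C)C)C(C)C | intermediate
5 | [4-(7-bromoheptyl)phenoxy]triisopropylsilane | CC(C)[Si](Oc1ccc(CCCCCCCBr)cc1)(C(C)C)C(C)C | intermediate
6 | lithium (trimethylsilyl)acetylide | [Li]C#C[Si](C)(C)C | starting material
7 | trimethyl(9-{4-[(triisopropylsilyl)oxy]phenyl}non-1-yn-1-yl)silane | CC(C)[Si](Oc1ccc(CCCCCCCC#C[Si](C)(C)C)cc1)(C(C)C)C(C)C | intermediate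
8 | triisopropyl[4-(non-8-yn-1-yl)phenoxy]silane | CC(C)[Si](Oc1ccc(CCCCCCCC#C)cc1)(C(C)C)C(C)C | intermediate
9 | (R)-lactic acid | C[C@@H](O)C(=O)O | starting material
10 | pivalaldehyde | CC(C)(C)C=O | starting material
11 | (2R,5R)-2-tert-butyl-5-methyl-1,3-dioxolan-4-one | C[C@H]1O[C@@H](C(C)(C)C)OC1=O | intermediate
12 | 2,3-dibromopropene | C=C(Br)CBr | starting material
13 | lithium (2R)-2-tert-butyl-5-methyl-1,3-dioxol-4-olate (enolate of 11) | [Li+].CC1=C([O-])O[C@H](C(C)(C)C)O1 | intermediate
14 | (2R,5S)-5-(2-bromoprop-2-en-1-yl)-2-tert-butyl-5-methyl-1,3-dioxolan-4-one | C[C@@]1(CC(Br)=C)O[C@@H](C(C)(C)C)OC1=O | intermediate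
15 | (2R,5S)-5-(2-bromoprop-2-en-1-yl)-2-tert-butyl-5-methyl-1,3-dioxolan-4-ol (lactol epimers) | C[C@@]1(CC(Br)=C)O[C@@H](C(C)(C)C)OC1O | intermediate
16 | (2S)-4-bromo-1,1-dimethoxy-2-methylpent-4-en-2-ol | COC(OC)[C@@](C)(O)CC(Br)=C | intermediate
17 | (2S)-1,1-dimethoxy-2-methyl-4-methylidene-13-{4-[(triisopropylsilyl)oxy]phenyl}tridec-5-yn-2-ol | COC(OC)[C@@](C)(O)CC(=C)C#CCCCCCCCc1ccc(O[Si](C(C)C)(C(C)C)C(C)C)cc1 | intermediate
18 | (2S)-1-hydroperoxy-1-methoxy-2-methyl-4-methylidene-13-{4-[(triisopropylsilyl)oxy]phenyl}tridec-5-yn-2-ol (C3 epimers, target numbering) | COC(OO)[C@@](C)(O)CC(=C)C#CCCCCCCCc1ccc(O[Si](C(C)C)(C(C)C)C(C)C)cc1 | intermediate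
19 | N-iodosuccinimide | O=C1CCC(=O)N1I | starting material
20 | (4S,6S)-6-(iodomethyl)-3-methoxy-4-methyl-6-(9-{4-[(triisopropylsilyl)oxy]phenyl}non-1-yn-1-yl)-1,2-dioxan-4-ol (C3 anomers) | COC1OO[C@](CI)(C#CCCCCCCCc2ccc(O[Si](C(C)C)(C(C)C)C(C)C)cc2)C[C@]1(C)O | intermediate
21 | (4S,6S)-6-(iodomethyl)-3-methoxy-4-methyl-6-[(1Z)-9-{4-[(triisopropylsilyl)oxy]phenyl}non-1-en-1-yl]-1,2-dioxan-4-ol | COC1OO[C@](CI)(/C=C\CCCCCCCc2ccc(O[Si](C(C)C)(C(C)C)C(C)C)cc2)C[C@]1(C)O | intermediate
22 | (4S,6R)-6-(iodomethyl)-3-methoxy-4-methyl-6-(9-{4-[(triisopropylsilyl)oxy]phenyl}nonyl)-1,2-dioxan-4-ol | COC1OO[C@](CI)(CCCCCCCCCc2ccc(O[Si](C(C)C)(C(C)C)C(C)C)cc2)C[C@]1(C)O | intermediate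
23 | (4S,6R)-3-methoxy-4,6-dimethyl-6-(9-{4-[(triisopropylsilyl)oxy]phenyl}nonyl)-1,2-dioxan-4-ol | COC1OO[C@](C)(CCCCCCCCCc2ccc(O[Si](C(C)C)(C(C)C)C(C)C)cc2)C[C@]1(C)O | intermediate
24 | allyl(chloro)dimethylsilane | C=CC[Si](C)(C)Cl | starting material
25 | {[(4S,6R)-3-methoxy-4,6-dimethyl-6-(9-{4-[(triisopropylsilyl)oxy]phenyl}nonyl)-1,2-dioxan-4-yl]oxy}dimethyl(prop-2-en-1-yl)silane | COC1OO[C@](C)(CCCCCCCCCc2ccc(O[Si](C(C)C)(C(C)C)C(C)C)cc2)C[C@]1(C)O[Si](C)(C)CC=C | intermediate
26 | {[(3S,4S,6R)-4,6-dimethyl-3-(prop-2-en-1-yl)-6-(9-{4-[(triisopropylsilyl)oxy]phenyl}nonyl)-1,2-dioxan-4-yl]oxy}dimethylsilyl trifluoromethanesulfonate | C=CC[C@@H]1OO[C@](C)(CCCCCCCCCc2ccc(O[Si](C(C)C)(C(C)C)C(C)C)cc2)C[C@]1(C)O[Si](C)(C)OS(=O)(=O)C(F)(F)F | intermediate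
27 | (3S,4S,6R)-4,6-dimethyl-3-(prop-2-en-1-yl)-6-(9-{4-[(triisopropylsilyl)oxy]phenyl}nonyl)-1,2-dioxan-4-ol | C=CC[C@@H]1OO[C@](C)(CCCCCCCCCc2ccc(O[Si](C(C)C)(C(C)C)C(C)C)cc2)C[C@]1(C)O | intermediate
28 | 3-[(3S,4S,6R)-4-hydroxy-4,6-dimethyl-6-(9-{4-[(triisopropylsilyl)oxy]phenyl}nonyl)-1,2-dioxan-3-yl]propane-1,2-diol | OCC(O)C[C@@H]1OO[C@](C)(CCCCCCCCCc2ccc(O[Si](C(C)C)(C(C)C)C(C)C)cc2)C[C@]1(C)O | intermediate
29 | 2-[(3S,4S,6R)-4-hydroxy-4,6-dimethyl-6-(9-{4-[(triisopropylsilyl)oxy]phenyl}nonyl)-1,2-dioxan-3-yl]acetaldehyde | O=CC[C@@H]1OO[C@](C)(CCCCCCCCCc2ccc(O[Si](C(C)C)(C(C)C)C(C)C)cc2)C[C@]1(C)O | intermediate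
30 | O-triisopropylsilyl plakortolide F lactol (C1 hemiacetal; 3S,4S,6R) | C[C@@]1(CCCCCCCCCc2ccc(O[Si](C(C)C)(C(C)C)C(C)C)cc2)C[C@]2(C)OC(O)C[C@@H]2OO1 | intermediate
31 | O-triisopropylsilyl plakortolide F (3S,4S,6R) | C[C@@]1(CCCCCCCCCc2ccc(O[Si](C(C)C)(C(C)C)C(C)C)cc2)C[C@]2(C)OC(=O)C[C@@H]2OO1 | intermediate
32 | plakortolide F (3S,4S,6R; 1,2-dioxane cis-fused at C3–C4 to the γ-lactone, 4-methyl, 6-methyl, 6-[9-(4-hydroxyphenyl)nonyl]) | C[C@@]1(CCCCCCCCCc2ccc(O)cc2)C[C@]2(C)OC(=O)C[C@@H]2OO1 | target

**Totals**

Total step count: 18.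
Longest linear sequence: 14 steps (steps 5–18 from (R)-lactic acid; the arylnonyne branch, steps 1–4 then 9–18, is equally long).

**Steps most likely to fail**

1. Step 15 (proposed new method). The peroxycarbenium ion may not be intercepted by the tethered allylsilane: the silyl tether may be lost before ionisation, the ring may open by ionisation at the endocyclic C3–O bond, or Hock-type fragmentation may take over. Fallback with known chemistry: setting out from 23, the C3 methoxy group is replaced intermolecularly by the ketene silyl acetal of methyl acetate (1-methoxy-1-(trimethylsilyloxy)ethene, TMSOTf cat., CH2Cl2, −78 °C), the established Mukaiyama-type trapping of peroxycarbenium ions. This should give the methyl (4-hydroxy-1,2-dioxan-3-yl)acetate F1 as a mixture of C3 epimers. Brief treatment with CSA in CH2Cl2 then lactonises only the epimer whose side chain is cis to the C4 hydroxyl. The route is rejoined at 31, and the unlactonised trans hydroxy ester is removed by chromatography; steps 14–17 are bypassed.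

2. Step 10. Ionisation of the acetal next to the electron-withdrawing carbinol may be slow, and forcing it risks over-exchange to the geminal dihydroperoxide or acid-induced decomposition of the product. Fallback: setting out from 17, the acetal is hydrolysed (aq. HCl, THF, rt) to the α-hydroxy aldehyde F2. Hydrogen peroxide then adds to the free carbonyl group in methanol with catalytic acid (50% H2O2, MeOH, TsOH cat., 0 °C), which does not require the difficult ionisation. This should return the methoxy hydroperoxide 18.

3. Step 11. The free α-methoxy hydroperoxide may be consumed by the iodonium source (oxidation, acid-promoted Hock cleavage) before the 6-exo closure, or the iodonium ion may be diverted to the alkyne. Fallback: setting out from 17, the acetal is exchanged with anhydrous tert-butyl hydroperoxide (CSA cat., CH2Cl2) to give the tert-butyl peroxy acetal F3, a stable dialkyl peroxide. Its distal oxygen closes onto the iodonium-activated alkene (NIS, CH2Cl2, 0 °C) to a cyclic peroxonium ion that loses the tert-butyl group as isobutene. This is the known dealkylative halocyclisation of unsaturated tert-butyl peroxides, and it rejoins the route at 20.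

**Further compounds**

F1 | step 15 | methyl 2-[(4S,6R)-4-hydroxy-4,6-dimethyl-6-(9-{4-[(triisopropylsilyl)oxy]phenyl}nonyl)-1,2-dioxan-3-yl]acetate (C3 epimers) | COC(=O)CC1OO[C@](C)(CCCCCCCCCc2ccc(O[Si](C(C)C)(C(C)C)C(C)C)cc2)C[C@]1(C)O
F2 | step 10 | (2S)-2-hydroxy-2-methyl-4-methylidene-13-{4-[(triisopropylsilyl)oxy]phenyl}tridec-5-ynal | O=C[C@@](C)(O)CC(=C)C#CCCCCCCCc1ccc(O[Si](C(C)C)(C(C)C)C(C)C)cc1
F3 | step 11 | (2S)-1-(tert-butylperoxy)-1-methoxy-2-methyl-4-methylidene-13-{4-[(triisopropylsilyl)oxy]phenyl}tridec-5-yn-2-ol (C1 epimers) | COC(OOC(C)(C)C)[C@@](C)(O)CC(=C)C#CCCCCCCCc1ccc(O[Si](C(C)C)(C(C)C)C(C)C)cc1
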